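The earlier runs and the new flask stem from a simulated flask for substances that don't exist; the scatter is artificial.

If the flask had really stopped by 20 h, I wanted to know what had stopped it. The answer would tell me which option could restart it. South is this flask followed so far.

| setting | south | east | flask |
|---|---|---|---|
| left-handed substrate | 0.20 M | 0.20 M | 0.20 M |
| right-handed substrate | 0.20 M | 0.20 M | 0.20 M |
| solid reagent | 0.60 equiv | 0.60 equiv | 0.600 equiv |
| free catalyst | 0.1 mol% | 0.05 mol% | 0.1 mol% |
| remark | the very flask that is asked about, followed so far | run made earlier |  |
| time |  |  | 20 h |

| run | time / h | left-handed product / % | left-handed substrate / % |
|---|---|---|---|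
| south | 4.00 | 20.8 | 31.0 |
| south | 8.00 | 21.6 | 29.8 |
| south | 12.0 | 20.0 | 28.1 |
| south | 15.0 | 20.5 | 29.7 |
| east | 0.667 | 2.8 | 46.2 |
| east | 1.33 | 7.2 | 39.8 |
| east | 2.00 | 12.1 | 37.1 |
| east | 3.00 | 18.5 | 31.0 |

(standard deviation of a reading: 1 percentage point)

- spring: at 20 h add free catalyst, 50.0 % of the amount charged, then wait 6.0 h
- noon: at 20 h add left-handed substrate, 50.0 % of the amount charged, then wait 6.0 h
- autumn: at 20 h take out 90 % of the left-handed product then present, then wait 6.0 h
- dusk: change nothing and wait 6.0 h more

- free catalyst is single-handed; left-handed substrate and right-handed substrate are mirror images of each other, charged as a racemate, each of them at the stated concentration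
- solid, in amounts per volume of the solution: solid reagent
- left-handed product that was removed still counts
- the numbers in the tables scatter by 1 percentage point (one standard deviation)
- at the start none of the solid reagent is in solution
- additions bring no volume worth counting

- left-handed product, in percent of the left-handed substrate and right-handed substrate together first charged, at 20 h
- the option that brings most further left-handed product ("none" if no option brings more than 2 percentage points) (spring / noon / autumn / dusk / none)
- left-handed product present, with what was taken out counted in, in percent of the left-handed substrate and right-handed substrate together first charged, after spring
- left-handed product present, with what was taken out counted in, in percent of the left-handed substrate and right-handed substrate together first charged, after noon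

I went up the time scales from the fastest. The east readings ran nearly straight, so I took the catalyst to use the reagent as fast as the solid fed it into solution. That made the coupling the fast step, and I let it keep pace with the dissolving. South's four readings averaged 20.7 %. At its pace, east needed 3.08 h to reach that level, which is less than the 4.00 h of south's first reading. So the dissolving looked finished long before 20 h, and the flask should then stand still.

A dying catalyst did not fit. East, with half the catalyst of south, reached 18.5 %, more than the 10.3 % that is half of south's average.

So I reckoned with the reagent. Taken one to one, its charge covers 30.0 % of both substrates together, and I called that the budget. I took solid reagent as the limiting reagent. The left-handed share, the part of the budget that ends as left-handed product, was 69.1 %. I assigned the remainder to right-handed substrate, which no reading follows. My call was about 20.7 % now and the same after spring and after noon. I expected no option to be worth taking, since none of them brings reagent.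

The forecast differed from my call on the options. It said 20.7 % now, autumn as best, 20.7 % after spring and 31 % after noon, on these grounds: “My best reading is an equilibrium with solid reagent still present”.

The flask gave 20.0 % at 20 h, and the answer on the options was none. Spring ended at 20.0 % and noon at 20.0 %, and autumn gained 0 percentage points.

    partner + free catalyst + right-handed substrate → free catalyst + right-handed product (k = 17.9 L² mol⁻² s⁻¹)
    solid reagent ⇌ partner, rate k2*(cs2 - [partner]) while solid is left; crystals form when [partner] > cs2 (solubility = 0.130 M, k = 1.02 × 10⁻⁴ s⁻¹)
    partner + free catalyst → spent catalyst (k = 1.80 × 10⁻⁴ L mol⁻¹ s⁻¹)
    partner + free catalyst + left-handed substrate → free catalyst + left-handed product (k = 41.2 L² mol⁻² s⁻¹)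

At 20 h the flask held 0 % of its solid reagent, with 20.0 % left-handed product and 9.97 % right-handed product. Together they made 30.0 %, which matched the budget. The neighbour flask with 1.00 equiv of solid reagent had a budget of 50.0 %, and my share of 69.1 % gave it 34.5 %. At 20 h that neighbour flask held 0 % solid reagent, 18.0 % right-handed product and 32.0 % left-handed product, a share of 64.0 %.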